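**Retrosynthetic overview**

- Target ⇐ BCl3 cleavage of the O-methyl groups at C2 (ring B) and C2′ (ring A) ⇐ formylation at C3′ ⇐ depside with ring A still bearing hydrogen at C3′.
- Ring A ⇐ [4+2] benzannulation forming C1′–C2′ and C5′–C6′: C1′ and C6′ are the alkyne carbons of a but-2-ynoate already esterified to O4 of ring B, and C2′–C5′ come from a 1,1-dimethoxy-3-silyloxypenta-1,3-diene.
- Feature used: in the benzoyl ring A, C1′ (depside carbonyl) and C6′ (methyl) are adjacent, and C2′(O)–C3′–C4′(O)–C5′(Me) is a 1,1,3-oxygenated pentadiene. The crowded ester C1′–C(=O)–O–C4, flanked by C2′/C6′ and by the C3/C5 methyls, is therefore made while the acyl group is still a slim alkyne.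
- Ynoate ⇐ methyl beta-orcinolcarboxylate (C5 formylation, hydrogenolysis to methyl, O4 acylation with but-2-ynoic acid, O2 methylation); diene ⇐ propanoyl chloride + 1,1-dimethoxyethene, then enol silylation.
- Ring order: ring B is bought; ring A is built last, on the finished ester.

Key step: step 7

Remark: the target has no stereocentre, so the only stereochemical element in the route is the Z enol ether of the diene. Ring B is numbered C1–C6 from the CO2Me carbon and ring A C1′–C6′ from the carbon bearing the depside carbonyl.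

**Route**

Step 1
Reactants: 1 methyl 2,4-dihydroxy-3,6-dimethylbenzoate (methyl beta-orcinolcarboxylate)
Product: 2 methyl 5-formyl-2,4-dihydroxy-3,6-dimethylbenzoate
Conditions: Cl2CHOMe, TiCl4, CH2Cl2, 0 °C to rt; then aq. HCl
Reagents that add atoms: dichloromethyl methyl ether (COC(Cl)Cl); water (O)
Why: Rieche formylation, in which the TiCl4-activated dichloromethyl ether attacks C5, the only unsubstituted ring carbon (ortho to the C4 hydroxyl, para to the C2 hydroxyl), and the titanium-bound adduct is hydrolysed to the aldehyde on work-up.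

Step 2
Reactants: 2 methyl 5-formyl-2,4-dihydroxy-3,6-dimethylbenzoate
Product: 4 methyl 2,4-dihydroxy-3,5,6-trimethylbenzoate, via benzylic alcohol 3 (not isolated)
Conditions: H2 (1 atm), 10% Pd/C, AcOH, cat. HClO4, rt
Reagents that add atoms: none
Why: Catalytic hydrogenation followed by acid-assisted benzylic hydrogenolysis, which should take an aldehyde on an electron-rich ring ortho and para to hydroxyl groups through the benzylic alcohol to the methyl group without touching the ester or the ring.

Step 3
Reactants: 4 methyl 2,4-dihydroxy-3,5,6-trimethylbenzoate; 5 but-2-ynoic acid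
Product: 7 methyl 4-(but-2-ynoyloxy)-2-hydroxy-3,5,6-trimethylbenzoate, via O-acylisourea 6 (not isolated)
Conditions: DCC, DMAP (cat.), CH2Cl2, 0 °C to rt
Reagents that add atoms: none
Why: Steglich esterification, selective for the C4 hydroxyl because the C2 hydroxyl is tied up in a hydrogen bond to the ester carbonyl, and feasible at this doubly ortho-methylated oxygen because the acyl partner is a small linear ynoyl group.

Step 4
Reactants: 7 methyl 4-(but-2-ynoyloxy)-2-hydroxy-3,5,6-trimethylbenzoate
Product: 8 3-methoxy-4-(methoxycarbonyl)-2,5,6-trimethylphenyl but-2-ynoate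
Conditions: MeI (excess), K2CO3, acetone, rt to 40 °C
Reagents that add atoms: iodomethane (CI)
Why: Williamson etherification of the chelated phenol, which should outrun conjugate addition and acyl transfer because the ynoate is beta-substituted, the aryl ester is shielded by two ortho methyls and iodomethane is in large excess.

Step 5
Reactants: 9 propanoyl chloride; 10 1,1-dimethoxyethene
Product: 11 1,1-dimethoxypent-1-en-3-one
Conditions: Et3N, Et2O, 0 °C to rt
Reagents that add atoms: none
Why: C-acylation of a ketene acetal at its nucleophilic carbon by an acid chloride with loss of HCl to the amine, the route used for the lower homologue from acetyl chloride.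

Step 6
Reactants: 11 1,1-dimethoxypent-1-en-3-one
Product: 13 (Z)-1,1-dimethoxy-3-(trimethylsilyloxy)penta-1,3-diene, via lithium enolate 12 (not isolated)
Conditions: LiN(iPr)2 (LDA), THF, −78 °C; then Me3SiCl, −78 °C to rt
Reagents that add atoms: chlorotrimethylsilane (C[Si](C)(C)Cl)
Why: Kinetic deprotonation at the ethyl CH2 and O-silylation of the cross-conjugated enolate, where an alkenyl ethyl ketone is expected to favour the enolate with methyl cis to oxygen (Z), and any E isomer, whose methyl would point into the diene cleft against a methoxy group, should be a poorly reactive spectator in step 7.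

Step 7
Reactants: 8 3-methoxy-4-(methoxycarbonyl)-2,5,6-trimethylphenyl but-2-ynoate; 13 (Z)-1,1-dimethoxy-3-(trimethylsilyloxy)penta-1,3-diene
Product: 16 3-methoxy-4-(methoxycarbonyl)-2,5,6-trimethylphenyl 4-hydroxy-2-methoxy-5,6-dimethylbenzoate (3′-deformyl-2,2′-di-O-methylpseudocyphellarin A), via cycloadduct 14 (not isolated), via aryl silyl ether 15 (not isolated)
Conditions: 13 (3 equiv), PhMe, 120 °C, sealed tube; then 1 M HCl, THF, rt
Reagents that add atoms: none
Why: A thermal, concerted but asynchronous normal-demand Diels–Alder reaction between the electron-rich diene 13 and the electron-poor aryl ynoate 8, in which the methyl-bearing diene terminus (made nucleophilic by all three oxygens) bonds to the ynoate beta carbon to form C5′–C6′ and the ketene acetal carbon bonds to the alpha carbon to form C1′–C2′. Cyclohexa-1,4-diene 14 has a ketal at C2′ and a hydrogen at C5′, so it should aromatise by 1,4-loss of methanol to silyl ether 15, which the acidic work-up cleaves to phenol 16. The closest known reaction is the resorcylate synthesis from 1,1-dimethoxy-3-(trimethylsilyloxy)buta-1,3-diene and alkyl but-2-ynoates; the terminal methyl on the diene and the hindered aryl ester are the extensions. Ring A is closed by a suprafacial intermolecular [4+2] annulation from the s-cis conformer of the Z diene, both ring bonds being formed in the one step. The C5′ stereocentre of 14 is transient, formed as a racemate and erased on aromatisation, so no stereocontrol is required. The selectivity needed is regiochemical (ester carbon next to the methoxy carbon, the two methyls adjacent), and it is secured by matching the nucleophilic diene terminus with the electrophilic beta carbon; ring B has no free ring position and no acidic hydrogen to consume the diene.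

Step 8
Reactants: 16 3-methoxy-4-(methoxycarbonyl)-2,5,6-trimethylphenyl 4-hydroxy-2-methoxy-5,6-dimethylbenzoate
Product: 17 3-methoxy-4-(methoxycarbonyl)-2,5,6-trimethylphenyl 3-formyl-4-hydroxy-2-methoxy-5,6-dimethylbenzoate (2,2′-di-O-methylpseudocyphellarin A)
Conditions: Cl2CHOMe, TiCl4, CH2Cl2, −78 to 0 °C; then aq. HCl
Reagents that add atoms: dichloromethyl methyl ether (COC(Cl)Cl); water (O)
Why: Rieche formylation directed by the titanium phenoxide of the C4′ hydroxyl to C3′, the only aromatic carbon in the molecule that bears hydrogen and one activated by the flanking hydroxyl and methoxy groups.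

Step 9
Reactants: 17 3-methoxy-4-(methoxycarbonyl)-2,5,6-trimethylphenyl 3-formyl-4-hydroxy-2-methoxy-5,6-dimethylbenzoate
Product: 18 pseudocyphellarin A
Conditions: BCl3, CH2Cl2, −78 to 0 °C; then H2O
Reagents that add atoms: none
Why: Chelation-controlled Lewis acid ether cleavage, in which BCl3 removes only methyl ethers whose oxygen can chelate boron with an ortho carbonyl (C2′ methoxy beside the formyl and depside carbonyls, C2 methoxy beside the methyl ester), so the methyl ester and the depside link should survive at low temperature.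

**Compound list**

1 | methyl 2,4-dihydroxy-3,6-dimethylbenzoate (methyl beta-orcinolcarboxylate) | COC(=O)c1c(C)cc(O)c(C)c1O | starting material
2 | methyl 5-formyl-2,4-dihydroxy-3,6-dimethylbenzoate | COC(=O)c1c(C)c(C=O)c(O)c(C)c1O | intermediate
3 | methyl 2,4-dihydroxy-5-(hydroxymethyl)-3,6-dimethylbenzoate (benzylic alcohol, not isolated) | COC(=O)c1c(C)c(CO)c(O)c(C)c1O | intermediate
4 | methyl 2,4-dihydroxy-3,5,6-trimethylbenzoate | COC(=O)c1c(C)c(C)c(O)c(C)c1O | intermediate
5 | but-2-ynoic acid | CC#CC(=O)O | starting material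
6 | O-(but-2-ynoyl)-N,N'-dicyclohexylisourea (not isolated) | CC#CC(=O)OC(=NC1CCCCC1)NC1CCCCC1 | intermediate
7 | methyl 4-(but-2-ynoyloxy)-2-hydroxy-3,5,6-trimethylbenzoate | CC#CC(=O)Oc1c(C)c(C)c(C(=O)OC)c(O)c1C | intermediate
8 | 3-methoxy-4-(methoxycarbonyl)-2,5,6-trimethylphenyl but-2-ynoate | CC#CC(=O)Oc1c(C)c(C)c(C(=O)OC)c(OC)c1C | intermediate
9 | propanoyl chloride | CCC(=O)Cl | starting material
10 | 1,1-dimethoxyethene | C=C(OC)OC | starting material
11 | 1,1-dimethoxypent-1-en-3-one | CCC(=O)C=C(OC)OC | intermediate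
12 | lithium (Z)-1,1-dimethoxypenta-1,3-dien-3-olate (not isolated) | C/C=C(\[O-])C=C(OC)OC.[Li+] | intermediate
13 | (Z)-1,1-dimethoxy-3-(trimethylsilyloxy)penta-1,3-diene | C/C=C(\O[Si](C)(C)C)C=C(OC)OC | intermediate
14 | 3-methoxy-4-(methoxycarbonyl)-2,5,6-trimethylphenyl 6,6-dimethoxy-2,3-dimethyl-4-(trimethylsilyloxy)cyclohexa-1,4-diene-1-carboxylate (racemic at the CH(CH3) ring carbon, not isolated) | COC(=O)c1c(C)c(C)c(OC(=O)C2=C(C)C(C)C(O[Si](C)(C)C)=CC2(OC)OC)c(C)c1OC | intermediate
15 | 3-methoxy-4-(methoxycarbonyl)-2,5,6-trimethylphenyl 2-methoxy-5,6-dimethyl-4-(trimethylsilyloxy)benzoate (not isolated) | COC(=O)c1c(C)c(C)c(OC(=O)c2c(C)c(C)c(O[Si](C)(C)C)cc2OC)c(C)c1OC | intermediate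
16 | 3-methoxy-4-(methoxycarbonyl)-2,5,6-trimethylphenyl 4-hydroxy-2-methoxy-5,6-dimethylbenzoate | COC(=O)c1c(C)c(C)c(OC(=O)c2c(C)c(C)c(O)cc2OC)c(C)c1OC | intermediate
17 | 3-methoxy-4-(methoxycarbonyl)-2,5,6-trimethylphenyl 3-formyl-4-hydroxy-2-methoxy-5,6-dimethylbenzoate | COC(=O)c1c(C)c(C)c(OC(=O)c2c(C)c(C)c(O)c(C=O)c2OC)c(C)c1OC | intermediate
18 | pseudocyphellarin A (3-hydroxy-4-(methoxycarbonyl)-2,5,6-trimethylphenyl 3-formyl-2,4-dihydroxy-5,6-dimethylbenzoate) | COC(=O)c1c(C)c(C)c(OC(=O)c2c(C)c(C)c(O)c(C=O)c2O)c(C)c1O | target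

**Step count**

Total: 9 steps. Longest linear sequence: 7 steps (steps 1, 2, 3, 4, 7, 8, 9); the diene branch (steps 5, 6) joins at step 7.

**Steps most likely to fail**

1. Step 7. Diene 13 may decay (silyl migration, hydrolysis by traces of water, oligomerisation) faster than it adds to a beta-methyl ynoate whose ester is flanked by two ortho methyls, or its ketene acetal carbon may be acylated by the aryl ester. The fallback sets out from 13 and 4 and comes back at 18; it builds ring A on a small ester and forms the depside bond afterwards by classical esterification.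
   - Diene 13 would be heated with methyl but-2-ynoate (CC#CC(=O)OC; neat, 120 °C, then 1 M HCl) to give methyl 4-hydroxy-2-methoxy-5,6-dimethylbenzoate F1.
   - Benzylation (BnBr, K2CO3, DMF) should give methyl 4-(benzyloxy)-2-methoxy-5,6-dimethylbenzoate F2.
   - Hydrolysis of the hindered ester (KOH, aqueous DMSO, 90 °C) should give 4-(benzyloxy)-2-methoxy-5,6-dimethylbenzoic acid F3.
   - Mixed-anhydride coupling ((CF3CO)2O, PhMe, rt) to the C4 hydroxyl of 4 should give 3-hydroxy-4-(methoxycarbonyl)-2,5,6-trimethylphenyl 4-(benzyloxy)-2-methoxy-5,6-dimethylbenzoate F4.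
   - Hydrogenolysis (H2, 10% Pd/C, EtOAc) should give 3-hydroxy-4-(methoxycarbonyl)-2,5,6-trimethylphenyl 4-hydroxy-2-methoxy-5,6-dimethylbenzoate F5.
   - Rieche formylation as in step 8 should give 3-hydroxy-4-(methoxycarbonyl)-2,5,6-trimethylphenyl 3-formyl-4-hydroxy-2-methoxy-5,6-dimethylbenzoate F6, and BCl3 at −78 °C should then cleave its single, doubly activated C2′ methyl ether to give 18.

2. Step 4. Under carbonate the chelated phenoxide may add to the ynoate beta carbon of a second molecule or exchange acyl groups, and the base may isomerise or cleave the aryl ynoate before the slow O-methylation is complete. The fallback sets out from 4 and comes back at 8; it reverses the order so that no ynoate ever meets base.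
   - Benzylation of 4 (BnBr, K2CO3, acetone), selective for the non-chelated C4 hydroxyl, should give methyl 4-(benzyloxy)-2-hydroxy-3,5,6-trimethylbenzoate F7.
   - Methylation (MeI, K2CO3, DMF) should give methyl 4-(benzyloxy)-2-methoxy-3,5,6-trimethylbenzoate F8.
   - Hydrogenolysis (H2, 10% Pd/C, EtOAc) should give methyl 4-hydroxy-2-methoxy-3,5,6-trimethylbenzoate F9, which would be esterified with 5 (DCC, cat. DMAP) to give 8.

3. Step 9. Cleavage of the ring B methyl ether, activated only by chelation to the ester carbonyl, may stall, and forcing conditions may bring chloride attack on the methyl ester or Lewis acid cleavage of the depside. The fallback sets out from 7 and comes back at 18; it carries the ring B oxygen as a benzyl ether, which BCl3 ionises at −78 °C without chelation help.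
   - Benzylation of 7 (BnBr, K2CO3, acetone) should give 3-(benzyloxy)-4-(methoxycarbonyl)-2,5,6-trimethylphenyl but-2-ynoate F10.
   - Cycloaddition with 13 under the conditions of step 7 should give 3-(benzyloxy)-4-(methoxycarbonyl)-2,5,6-trimethylphenyl 4-hydroxy-2-methoxy-5,6-dimethylbenzoate F11.
   - Rieche formylation as in step 8 should give 3-(benzyloxy)-4-(methoxycarbonyl)-2,5,6-trimethylphenyl 3-formyl-4-hydroxy-2-methoxy-5,6-dimethylbenzoate F12.
   - BCl3 (CH2Cl2, −78 °C) should remove the benzyl group and the C2′ methyl group to give 18; both rings are fully substituted, so the benzyl cation has no ring carbon to alkylate.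

Further compounds
F1 | step 7 | methyl 4-hydroxy-2-methoxy-5,6-dimethylbenzoate | COC(=O)c1c(C)c(C)c(O)cc1OC
F2 | step 7 | methyl 4-(benzyloxy)-2-methoxy-5,6-dimethylbenzoate | COC(=O)c1c(C)c(C)c(OCc2ccccc2)cc1OC
F3 | step 7 | 4-(benzyloxy)-2-methoxy-5,6-dimethylbenzoic acid | OC(=O)c1c(C)c(C)c(OCc2ccccc2)cc1OC
F4 | step 7 | 3-hydroxy-4-(methoxycarbonyl)-2,5,6-trimethylphenyl 4-(benzyloxy)-2-methoxy-5,6-dimethylbenzoate | COC(=O)c1c(C)c(C)c(OC(=O)c2c(C)c(C)c(OCc3ccccc3)cc2OC)c(C)c1O
F5 | step 7 | 3-hydroxy-4-(methoxycarbonyl)-2,5,6-trimethylphenyl 4-hydroxy-2-methoxy-5,6-dimethylbenzoate | COC(=O)c1c(C)c(C)c(OC(=O)c2c(C)c(C)c(O)cc2OC)c(C)c1O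
F6 | step 7 | 3-hydroxy-4-(methoxycarbonyl)-2,5,6-trimethylphenyl 3-formyl-4-hydroxy-2-methoxy-5,6-dimethylbenzoate | COC(=O)c1c(C)c(C)c(OC(=O)c2c(C)c(C)c(O)c(C=O)c2OC)c(C)c1O
F7 | step 4 | methyl 4-(benzyloxy)-2-hydroxy-3,5,6-trimethylbenzoate | COC(=O)c1c(C)c(C)c(OCc2ccccc2)c(C)c1O
F8 | step 4 | methyl 4-(benzyloxy)-2-methoxy-3,5,6-trimethylbenzoate | COC(=O)c1c(C)c(C)c(OCc2ccccc2)c(C)c1OC
F9 | step 4 | methyl 4-hydroxy-2-methoxy-3,5,6-trimethylbenzoate | COC(=O)c1c(C)c(C)c(O)c(C)c1OC
F10 | step 9 | 3-(benzyloxy)-4-(methoxycarbonyl)-2,5,6-trimethylphenyl but-2-ynoate | CC#CC(=O)Oc1c(C)c(C)c(C(=O)OC)c(OCc2ccccc2)c1C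
F11 | step 9 | 3-(benzyloxy)-4-(methoxycarbonyl)-2,5,6-trimethylphenyl 4-hydroxy-2-methoxy-5,6-dimethylbenzoate | COC(=O)c1c(C)c(C)c(OC(=O)c2c(C)c(C)c(O)cc2OC)c(C)c1OCc1ccccc1
F12 | step 9 | 3-(benzyloxy)-4-(methoxycarbonyl)-2,5,6-trimethylphenyl 3-formyl-4-hydroxy-2-methoxy-5,6-dimethylbenzoate | COC(=O)c1c(C)c(C)c(OC(=O)c2c(C)c(C)c(O)c(C=O)c2OC)c(C)c1OCc1ccccc1
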